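**Retrosynthetic overview**

1. Longipinane numbering is used throughout: C1 ketone, C2=C3 with CH3 on C3, C4 and C11 bridgeheads, C5 cyclobutane CH, C6 CMe2, C7 tiglate carbon, C8 CH2, C9 senecioate carbon, C10 quaternary. The strategy rests on the C10–C11 bond, which is shared by the six-membered ring C10–C11–C1–C2–C3–C4 and the seven-membered ring C5–C6–C7–C8–C9–C10–C11 and is flanked by C9 and C5; it becomes the alkene of a cyclohept-2-ene-1,4-dione dienophile.
2. Disconnections, last to first: C7 tiglate; C9 3-methylbut-2-enoate together with C7–OH (Evans–Tishchenko reduction of a C9-hydroxy C7-ketone); C1 ketone (allylic oxidation of the C2=C3 alkene); C5–O (radical deoxygenation); C4–C5 (SmI2 ketyl–enone 4-exo-trig closure); C10–C4 and C11–C1 (catalytic enantioselective Diels–Alder reaction of enedione ketal 7 with silyloxydiene 9).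
3. Enedione 7 is made from cycloheptane-1,3-dione by gem-dimethylation, mono-ketalisation, dehydrogenation, conjugate methylation with re-oxidation, and γ-oxidation.
4. Ring order: seven-membered ring (present in 1), six-membered ring (step 7), four-membered ring (step 11).

Key step: step 7

Assumption: the (S)-configured oxazaborolidinium salt is taken to leave open the face of 7 that leads to (10R,11S)-10; if the sense of induction proves opposite, the (R)-salt is used with nothing else changed.

Step 1
Reactants: 1 cycloheptane-1,3-dione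
Product: 2 2,2-dimethylcycloheptane-1,3-dione
Conditions: MeI (3 equiv), K2CO3, acetone, 56 °C
Reagents that add atoms: iodomethane (CI)
Why: Twofold C-alkylation of the 1,3-diketone enolate (enolate alkylation) at the carbon between the carbonyls, which becomes C6 with its two methyl groups.

Step 2
Reactants: 2 2,2-dimethylcycloheptane-1,3-dione
Product: 3 6,6-dimethyl-1,4-dioxaspiro[4.6]undecan-7-one
Conditions: HOCH2CH2OH (1.1 equiv), TsOH (cat.), toluene, reflux, water separator
Reagents that add atoms: ethane-1,2-diol (OCCO)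
Why: Acid-catalysed ketalisation of one of two equivalent carbonyls; the first dioxolane next to the quaternary carbon should make the remaining carbonyl too hindered for a second ketalisation, leaving C7 masked and C5 free.

Step 3
Reactants: 3 6,6-dimethyl-1,4-dioxaspiro[4.6]undecan-7-one
Product: 4 6,6-dimethyl-1,4-dioxaspiro[4.6]undec-8-en-7-one
Conditions: IBX (1.3 equiv), DMSO, 70 °C
Reagents that add atoms: none
Why: IBX-mediated α,β-dehydrogenation of a ketone; only the C11 side of the C5 carbonyl can enolise, so the C10=C11 enone should form regiospecifically.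

Step 4
Reactants: 4 6,6-dimethyl-1,4-dioxaspiro[4.6]undec-8-en-7-one
Product: 6 6,6,9-trimethyl-1,4-dioxaspiro[4.6]undec-8-en-7-one, via silyl enol ether 5 (not isolated)
Conditions: Me2CuLi, Me3SiCl, THF, −78 °C; then Pd(OAc)2 (1.1 equiv), MeCN, 23 °C
Reagents that add atoms: lithium dimethylcuprate ([Li+].C[Cu-]C); chlorotrimethylsilane (C[Si](C)(C)Cl) (kept only in 5)
Why: Cuprate conjugate addition places the methyl group on C10 and the enolate is trapped as silyl enol ether 5, whose Saegusa oxidation (palladium enolate, β-hydride elimination from C10) restores the enone.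

Step 5
Reactants: 6 6,6,9-trimethyl-1,4-dioxaspiro[4.6]undec-8-en-7-one
Product: 7 6,6,9-trimethyl-1,4-dioxaspiro[4.6]undec-8-ene-7,10-dione (2,5,5-trimethyl-6,6-ethylenedioxycyclohept-2-ene-1,4-dione)
Conditions: Pd(OH)2/C (5 mol%), t-BuOOH (5 equiv), K2CO3, CH2Cl2, 23 °C
Reagents that add atoms: tert-butyl hydroperoxide (CC(C)(C)OO)
Why: Palladium-catalysed γ-oxidation of an α,β-enone to an ene-1,4-dione by tert-butyl hydroperoxide (allylic peroxidation, then loss of tert-butanol); the ring methylene C9 should react in preference to the methyl group.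

Step 6
Reactants: 8 3-methylbut-3-en-2-one
Product: 9 3-methyl-2-(triisopropylsilyloxy)buta-1,3-diene
Conditions: i-Pr3SiOTf, Et3N, CH2Cl2, 0 °C
Reagents that add atoms: triisopropylsilyl trifluoromethanesulfonate (CC(C)[Si](OS(=O)(=O)C(F)(F)F)(C(C)C)C(C)C)
Why: Soft enolisation of the methyl ketone (silyl enol ether formation) gives the 2-silyloxydiene; the triisopropylsilyl group is chosen over trimethylsilyl so that the enol ether survives the cationic Lewis acid of step 7.

Step 7
Reactants: 7 6,6,9-trimethyl-1,4-dioxaspiro[4.6]undec-8-ene-7,10-dione; 9 3-methyl-2-(triisopropylsilyloxy)buta-1,3-diene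
Product: 10 (10R,11S)-7,7-(ethylenedioxy)-2-(triisopropylsilyloxy)-4,5-secolongipin-2-ene-5,9-dione (cis-fused bicyclo[5.4.0]undecene)
Conditions: (S)-3,3-diphenyl-1-(2-methylphenyl)tetrahydro-1H,3H-pyrrolo[1,2-c][1,3,2]oxazaborole·HN(SO2CF3)2 (20 mol%), CH2Cl2, −78 → −20 °C
Reagents that add atoms: none
Why: Lewis-acid-catalysed Diels–Alder reaction of a 2-silyloxydiene with a 2-methyl ene-1,4-dione, a known reaction type: the boron cation lowers the LUMO of the C10=C11 alkene and the [4+2] closure is concerted but asynchronous, the bond from the silyloxy-flanked diene CH2 to C11 running ahead of the bond from the other terminus to C10. The six-membered ring C10–C11–C1–C2–C3–C4 closes suprafacially on both partners, so the C10 methyl group and C11–H stay cis and the ring fusion is cis, which later places C4 (on C10) and C5 (on C11) on one face. C10 and C11 are set together by the face of the flat, achiral enedione that the catalyst leaves open. The step needs regioselectivity as well as facial selectivity: the required orientation is the one in which the enedione is polarised through the C9 carbonyl (the carbonyl on the methyl-bearing carbon, with unsubstituted C11 as acceptor), which is also the orientation expected for the uncatalysed addition. In the substrate this is supported by the open C8H2 side of the C9 carbonyl, by the C6 gem-dimethyl group and spiroketal next to the C5 carbonyl, and by the bulk of the triisopropylsilyloxy group, which keeps its end of the diene away from the quaternary centre forming at C10. No endo/exo question arises because the diene has no terminal substituent.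

Step 8
Reactants: 10 (10R,11S)-7,7-(ethylenedioxy)-2-(triisopropylsilyloxy)-4,5-secolongipin-2-ene-5,9-dione
Product: 11 (9R,10R,11S)-7,7-(ethylenedioxy)-9-hydroxy-2-(triisopropylsilyloxy)-4,5-secolongipin-2-en-5-one
Conditions: (S)-1-methyl-3,3-diphenyltetrahydro-1H,3H-pyrrolo[1,2-c][1,3,2]oxazaborole (20 mol%), BH3·SMe2, THF, −30 °C
Reagents that add atoms: none
Why: CBS reduction: the oxazaborolidine binds the C9 carbonyl anti to quaternary C10 (large) and syn to C8H2 (small) and delivers hydride to give the (9R)-alcohol, C9–O cis to the C10 methyl group, while the C5 carbonyl, branched on both sides, should be left.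

Step 9
Reactants: 11 (9R,10R,11S)-7,7-(ethylenedioxy)-9-hydroxy-2-(triisopropylsilyloxy)-4,5-secolongipin-2-en-5-one
Product: 12 9-O-triethylsilyl ether of 11
Conditions: Et3SiOTf, 2,6-lutidine, CH2Cl2, −78 °C
Reagents that add atoms: triethylsilyl trifluoromethanesulfonate (CC[Si](CC)(CC)OS(=O)(=O)C(F)(F)F)
Why: Silyl ether formation at the secondary alcohol, done at once so that the C9 hydroxyl cannot add across the seven-membered ring to the C5 carbonyl.

Step 10
Reactants: 12 9-O-triethylsilyl ether of 11
Product: 13 (9R,10R,11S)-7,7-(ethylenedioxy)-9-(triethylsilyloxy)-4,5-secolongipin-3-ene-2,5-dione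
Conditions: Pd(OAc)2 (1.2 equiv), DMSO, 45 °C
Reagents that add atoms: none
Why: Saegusa oxidation of the silyl enol ether: the palladium enolate at C3 undergoes β-hydride elimination towards ring carbon C4, giving the C2 ketone with the C3=C4 alkene that makes C4 a radical acceptor.

Step 11
Reactants: 13 (9R,10R,11S)-7,7-(ethylenedioxy)-9-(triethylsilyloxy)-4,5-secolongipin-3-ene-2,5-dione
Product: 15 7,7-(ethylenedioxy)-5-hydroxy-9-(triethylsilyloxy)longipin-2-en-2-yl trifluoromethanesulfonate, via samarium enolate alkoxide 14 (not isolated)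
Conditions: SmI2 (2.5 equiv), HMPA, THF, −78 °C; then PhNTf2, −78 → 0 °C
Reagents that add atoms: N-phenylbis(trifluoromethanesulfonimide) (O=S(=O)(N(c1ccccc1)S(=O)(=O)C(F)(F)F)C(F)(F)F); samarium diiodide ([Sm+2].[I-].[I-]) (kept only in 14)
Why: SmI2-mediated ketyl–olefin cyclisation (4-exo-trig, known for γ,δ-unsaturated carbonyl compounds with acceptor alkenes): electron transfer gives a C5 ketyl that bonds to the enone β-carbon C4, the cyclised α-keto radical is reduced at once to the samarium enolate, and O-triflation of that enolate fixes the C2=C3 double bond and keeps a C2 carbonyl from forming next to the new hydroxyl; C4 and C5 can be set only one way because both lie on the same face of the cis-fused bicycle, which puts the C5 hydroxyl on the side of the C1–C3 bridge.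

Step 12
Reactants: 15 7,7-(ethylenedioxy)-5-hydroxy-9-(triethylsilyloxy)longipin-2-en-2-yl trifluoromethanesulfonate
Product: 16 5-O-(methoxyoxalyl) ester of 15
Conditions: MeO2CCOCl, DMAP, pyridine, CH2Cl2, 0 → 23 °C
Reagents that add atoms: methyl chlorooxoacetate (COC(=O)C(Cl)=O)
Why: DMAP-catalysed acylation of the tertiary cyclobutanol with the small, very electrophilic oxalyl half-ester chloride gives the radical precursor without resort to an alkoxide, which would endanger the enol triflate, and no elimination is possible because every β-carbon is a bridgehead or quaternary.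

Step 13
Reactants: 16 5-O-(methoxyoxalyl) ester of 15
Product: 17 7,7-(ethylenedioxy)-9-(triethylsilyloxy)longipin-2-en-2-yl trifluoromethanesulfonate
Conditions: Bu3SnH, AIBN, toluene, 110 °C
Reagents that add atoms: none
Why: Barton-type radical deoxygenation of a tertiary methyl oxalate: stannyl radical addition and C–O scission give the C5 cyclobutyl radical, which should take hydrogen from the stannane faster than the four-membered ring opens; C5 can carry its hydrogen only on the side of the C1–C3 bridge, which is the configuration of the target.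

Step 14
Reactants: 17 7,7-(ethylenedioxy)-9-(triethylsilyloxy)longipin-2-en-2-yl trifluoromethanesulfonate
Product: 18 7,7-(ethylenedioxy)-9-(triethylsilyloxy)longipin-2-ene
Conditions: Pd(OAc)2 (5 mol%), PPh3, HCO2H, Et3N, DMF, 60 °C
Reagents that add atoms: none
Why: Palladium-catalysed formate reduction of the enol triflate (oxidative addition, formate-to-hydride exchange, reductive elimination) replaces the C2 oxygen by hydrogen and leaves the C2=C3 alkene with its methyl group on C3.

Step 15
Reactants: 18 7,7-(ethylenedioxy)-9-(triethylsilyloxy)longipin-2-ene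
Product: 19 7,7-(ethylenedioxy)-9-(triethylsilyloxy)longipin-2-en-1-one
Conditions: Rh2(caprolactamate)4 (1 mol%), t-BuOOH (5 equiv), K2CO3, CH2Cl2, 23 °C
Reagents that add atoms: tert-butyl hydroperoxide (CC(C)(C)OO)
Why: Dirhodium-catalysed allylic oxidation with tert-butyl hydroperoxide, the same change as α-pinene to verbenone: the ring methylene C1 is the only secondary allylic position (C4 is a bridgehead), so the C1 ketone conjugated with C2=C3 should form under basic conditions that leave the strained alkene, ketal and silyl ether intact.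

Step 16
Reactants: 19 7,7-(ethylenedioxy)-9-(triethylsilyloxy)longipin-2-en-1-one
Product: 20 9-hydroxylongipin-2-ene-1,7-dione
Conditions: 1 M HCl, THF, 23 °C
Reagents that add atoms: water (O)
Why: Acid hydrolysis cleaves the dioxolane and the triethylsilyl ether in one operation (ketal and silyl ether cleavage), uncovering the C7 ketone and the C9 hydroxyl as a β-hydroxy ketone.

Step 17
Reactants: 20 9-hydroxylongipin-2-ene-1,7-dione
Product: 21 7-hydroxy-9-(3-methylbut-2-enoyloxy)longipin-2-en-1-one
Conditions: SmI2 (0.3 equiv), 3-methylbut-2-enal (6 equiv), THF, −10 °C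
Reagents that add atoms: 3-methylbut-2-enal (CC(C)=CC=O)
Why: Evans–Tishchenko reduction: the C9 hydroxyl forms a samarium-bound hemiacetal with the aldehyde and passes its hydride to the C7 carbonyl through a six-membered transition state on the face of the C9–O bond, so C7–OH forms anti (trans) to C9–O while C9 ends as the 3-methylbut-2-enoate; the C1 enone has no β-hydroxyl and should not be reduced.

Step 18
Reactants: 21 7-hydroxy-9-(3-methylbut-2-enoyloxy)longipin-2-en-1-one
Product: 22 (4R,5S,7R,9R,10R,11R)-7-[(E)-2-methylbut-2-enoyloxy]-9-(3-methylbut-2-enoyloxy)longipin-2-en-1-one (CNP0257816.1)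
Conditions: (E)-2-methylbut-2-enoyl chloride, Et3N, DMAP, CH2Cl2, 40 °C
Reagents that add atoms: (E)-2-methylbut-2-enoyl chloride (C/C=C(\C)C(Cl)=O)
Why: DMAP-catalysed esterification of the hindered C7 alcohol with the acid chloride; the E-configured tiglate is the stable isomer and should be retained.

**Compound list**

1 | cycloheptane-1,3-dione | O=C1CCCCC(=O)C1 | starting material
2 | 2,2-dimethylcycloheptane-1,3-dione | O=C1CCCCC(=O)C1(C)C | intermediate
3 | 6,6-dimethyl-1,4-dioxaspiro[4.6]undecan-7-one | O=C1CCCCC2(OCCO2)C1(C)C | intermediate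
4 | 6,6-dimethyl-1,4-dioxaspiro[4.6]undec-8-en-7-one | O=C1C=CCCC2(OCCO2)C1(C)C | intermediate
5 | trimethylsilyl enol ether of the 9-methyl ketone (racemic, not isolated) | C[Si](C)(C)OC1=CC(C)CCC2(OCCO2)C1(C)C | intermediate
6 | 6,6,9-trimethyl-1,4-dioxaspiro[4.6]undec-8-en-7-one | O=C1C=C(C)CCC2(OCCO2)C1(C)C | intermediate
7 | 6,6,9-trimethyl-1,4-dioxaspiro[4.6]undec-8-ene-7,10-dione (enedione ketal, dienophile) | O=C1CC2(OCCO2)C(C)(C)C(=O)C=C1C | intermediate
8 | 3-methylbut-3-en-2-one | CC(=C)C(C)=O | starting material
9 | 3-methyl-2-(triisopropylsilyloxy)buta-1,3-diene | C=C(C)C(=C)O[Si](C(C)C)(C(C)C)C(C)C | intermediate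
10 | (10R,11S)-7,7-(ethylenedioxy)-2-(triisopropylsilyloxy)-4,5-secolongipin-2-ene-5,9-dione (cis-fused Diels–Alder adduct) | C12(OCCO1)CC(=O)[C@@]3(C)[C@H](CC(O[Si](C(C)C)(C(C)C)C(C)C)=C(C)C3)C(=O)C2(C)C | intermediate
11 | (9R,10R,11S)-9-hydroxy compound from 10 | C12(OCCO1)C[C@@H](O)[C@@]3(C)[C@H](CC(O[Si](C(C)C)(C(C)C)C(C)C)=C(C)C3)C(=O)C2(C)C | intermediate
12 | 9-O-triethylsilyl ether of 11 | C12(OCCO1)C[C@@H](O[Si](CC)(CC)CC)[C@@]3(C)[C@H](CC(O[Si](C(C)C)(C(C)C)C(C)C)=C(C)C3)C(=O)C2(C)C | intermediate
13 | 7,7-(ethylenedioxy)-9-(triethylsilyloxy)-4,5-secolongipin-3-ene-2,5-dione | C12(OCCO1)C[C@@H](O[Si](CC)(CC)CC)[C@@]3(C)[C@H](CC(=O)C(C)=C3)C(=O)C2(C)C | intermediate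
14 | bis(diiodosamarium) C2-enolate C5-alkoxide of the cyclised tricycle (trivalent samarium, not isolated) | C12(OCCO1)C[C@@H](O[Si](CC)(CC)CC)[C@@]3(C)[C@@H]4CC(O[Sm](I)I)=C(C)[C@H]3[C@]4(O[Sm](I)I)C2(C)C | intermediate
15 | 7,7-(ethylenedioxy)-5-hydroxy-9-(triethylsilyloxy)longipin-2-en-2-yl trifluoromethanesulfonate | C12(OCCO1)C[C@@H](O[Si](CC)(CC)CC)[C@@]3(C)[C@@H]4CC(OS(=O)(=O)C(F)(F)F)=C(C)[C@H]3[C@]4(O)C2(C)C | intermediate
16 | 5-O-(methoxyoxalyl) ester of 15 | C12(OCCO1)C[C@@H](O[Si](CC)(CC)CC)[C@@]3(C)[C@@H]4CC(OS(=O)(=O)C(F)(F)F)=C(C)[C@H]3[C@]4(OC(=O)C(=O)OC)C2(C)C | intermediate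
17 | 7,7-(ethylenedioxy)-9-(triethylsilyloxy)longipin-2-en-2-yl trifluoromethanesulfonate | C12(OCCO1)C[C@@H](O[Si](CC)(CC)CC)[C@@]3(C)[C@@H]4CC(OS(=O)(=O)C(F)(F)F)=C(C)[C@H]3[C@@H]4C2(C)C | intermediate
18 | 7,7-(ethylenedioxy)-9-(triethylsilyloxy)longipin-2-ene | C12(OCCO1)C[C@@H](O[Si](CC)(CC)CC)[C@@]3(C)[C@@H]4CC=C(C)[C@H]3[C@@H]4C2(C)C | intermediate
19 | 7,7-(ethylenedioxy)-9-(triethylsilyloxy)longipin-2-en-1-one | C12(OCCO1)C[C@@H](O[Si](CC)(CC)CC)[C@@]3(C)[C@@H]4C(=O)C=C(C)[C@H]3[C@@H]4C2(C)C | intermediate
20 | 9-hydroxylongipin-2-ene-1,7-dione | O=C1C[C@@H](O)[C@@]2(C)[C@@H]3C(=O)C=C(C)[C@H]2[C@@H]3C1(C)C | intermediate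
21 | 7-hydroxy-9-(3-methylbut-2-enoyloxy)longipin-2-en-1-one | O[C@@H]1C[C@@H](OC(=O)C=C(C)C)[C@@]2(C)[C@@H]3C(=O)C=C(C)[C@H]2[C@@H]3C1(C)C | intermediate
22 | (4R,5S,7R,9R,10R,11R)-7-[(E)-2-methylbut-2-enoyloxy]-9-(3-methylbut-2-enoyloxy)longipin-2-en-1-one | C/C=C(\C)C(=O)O[C@@H]1C[C@@H](OC(=O)C=C(C)C)[C@@]2(C)[C@@H]3C(=O)C=C(C)[C@H]2[C@@H]3C1(C)C | target

**Step count**

Total steps: 18. Longest linear sequence: 17 (steps 1–5 and 7–18; step 6 is a one-step side branch to the diene).

**Steps most likely to fail**

Step 7. The boron cation may bind the C5 carbonyl instead of the C9 carbonyl; the C5 carbonyl lies next to the vinylic C11–H and is conjugated with the methyl-bearing carbon, so it is likely the more basic site. The polarisation of the alkene would then be reversed, the silyloxy-bearing diene terminus would bond to C10, and the regioisomeric adduct would form. A loosely organised C9-bound complex could also give poor facial selectivity. The fallback sets out from 7 and 9. They are heated without catalyst (toluene, 110 °C, radical inhibitor), where the carbonyl on the methyl-bearing carbon should govern the orientation. This should give the racemic adduct, that is 10 together with its enantiomer, (10S,11R)-adduct F1. The racemate is put through the reduction of step 8. The (S)-oxazaborolidine should impose the same sense at C9 on both enantiomers, so 10 gives 11 and F1 gives the diastereomeric (9R,10S,11R)-alcohol F2, which is removed by chromatography. The route is rejoined at 11.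

Step 11. The 4-exo closure may be reversible, with ring opening of the cyclised radical before the second electron transfer. Plain reduction of the enone, pinacol-type coupling between C2 and C5, or incomplete triflation of the samarium enolate may also compete. The fallback sets out from 12 and closes the ring with a carbon radical instead of a ketyl. LiAlH4 (THF, 0 °C) reduces the C5 ketone to the C5 alcohol F3. 1,1'-Thiocarbonyldiimidazole with DMAP (toluene, 80 °C) gives the imidazolyl thiocarbonate F4. 2,3-Dichloro-5,6-dicyano-1,4-benzoquinone with 2,6-lutidine (MeCN, 0 °C) oxidises the silyl enol ether to the enone thiocarbonate F5 without palladium. Slow addition of Bu3SnH/AIBN (benzene, 80 °C) releases a secondary C5 radical that closes 4-exo-trig onto C4; the α-keto radical takes hydrogen and gives the C5-deoxygenated tricyclic C2 ketone F6. Tf2O with 2,6-di-tert-butyl-4-methylpyridine (CH2Cl2, 0 °C) converts F6 into the more substituted enol triflate. The route is rejoined at 17, and steps 12 and 13 are no longer needed.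

Step 12. Acylation of the tertiary C5 hydroxyl may stall, because it points into the C1–C3 bridge and is flanked by C6 and two bridgeheads, and the later radical step depends on it. The fallback sets out from 15 and changes both the order and the activating group. The enol triflate is removed first with Pd(OAc)2/PPh3, HCO2H and Et3N (DMF, 60 °C) to give the 5-hydroxy alkene F7. With no triflate left, the alkoxide can be made with KH and added to CS2, a smaller electrophile, then methylated with MeI to give the S-methyl xanthate F8. Bu3SnH/AIBN (toluene, 110 °C) then removes the C5 oxygen. The route is rejoined at 18.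

**Further compounds**

F1 | step 7 | (10S,11R)-adduct, enantiomer of 10 | C12(OCCO1)CC(=O)[C@]3(C)[C@@H](CC(O[Si](C(C)C)(C(C)C)C(C)C)=C(C)C3)C(=O)C2(C)C
F2 | step 7 | (9R,10S,11R)-alcohol from F1, diastereomer of 11 | C12(OCCO1)C[C@@H](O)[C@]3(C)[C@@H](CC(O[Si](C(C)C)(C(C)C)C(C)C)=C(C)C3)C(=O)C2(C)C
F3 | step 11 | C5 alcohol from 12 (C5 epimers) | C12(OCCO1)C[C@@H](O[Si](CC)(CC)CC)[C@@]3(C)[C@H](CC(O[Si](C(C)C)(C(C)C)C(C)C)=C(C)C3)C(O)C2(C)C
F4 | step 11 | O-(imidazol-1-ylthiocarbonyl) derivative of F3 | C12(OCCO1)C[C@@H](O[Si](CC)(CC)CC)[C@@]3(C)[C@H](CC(O[Si](C(C)C)(C(C)C)C(C)C)=C(C)C3)C(OC(=S)n4ccnc4)C2(C)C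
F5 | step 11 | C2-keto C3=C4 enone bearing the C5 imidazolyl thiocarbonate | C12(OCCO1)C[C@@H](O[Si](CC)(CC)CC)[C@@]3(C)[C@H](CC(=O)C(C)=C3)C(OC(=S)n4ccnc4)C2(C)C
F6 | step 11 | 7,7-(ethylenedioxy)-9-(triethylsilyloxy)longipinan-2-one (C3 epimers) | C12(OCCO1)C[C@@H](O[Si](CC)(CC)CC)[C@@]3(C)[C@@H]4CC(=O)C(C)[C@H]3[C@@H]4C2(C)C
F7 | step 12 | 7,7-(ethylenedioxy)-9-(triethylsilyloxy)longipin-2-en-5-ol | C12(OCCO1)C[C@@H](O[Si](CC)(CC)CC)[C@@]3(C)[C@@H]4CC=C(C)[C@H]3[C@]4(O)C2(C)C
F8 | step 12 | O-C5 S-methyl xanthate of F7 | C12(OCCO1)C[C@@H](O[Si](CC)(CC)CC)[C@@]3(C)[C@@H]4CC=C(C)[C@H]3[C@]4(OC(=S)SC)C2(C)C
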